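**Retrosynthetic overview**
1. The C3–Br bond is made last, by retentive deoxybromination (Cl participation) of the tertiary trans‑chlorohydrin 15.
2. Key step: the C6–C11 bond forms by solvolysis of an enantioenriched bromochloride to a bromonium ion, closed by an allylsilane. This one step makes ring A, the spiro carbon C6, the equatorial C10–Br and the C7=CH2 group.
3. The (Z)‑allylsilane is unmasked from a stereodefined enol triflate (s‑trans conjugate reduction, then triflation). The triflate is inert to electrophiles, so ring B can be epoxidised (Shi) and opened with chloride while it is in place.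
4. The C8–C9 bond comes from an anti‑selective (Cornforth) aldol of a dienyl methyl ketone with (S)‑2‑bromo‑3‑chloro‑3‑methylbutanal, itself from catalytic enantioselective bromochlorination of prenol.
5. Ring order: ring B first, as an achiral cyclohexadiene building block; ring A last. The spirocentre is not made by a Diels–Alder reaction or RCM.

Assumption 1: chamigrane numbering is used. Ring B is C1–C6 (C6 spiro, C2–Cl, C3–Br/CH3‑15). Ring A is C6–C11 (C7=C14H2, C9–O, C10–Br, C11 Me2). The target is (2S,3S,6R,9S,10R).
Assumption 2: in step 1 the ligand antipode that gives (S)‑2 is used. The sense of induction is assumed, and both antipodes are accessible.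

**Step 1**
Reactants: 1, 3‑methylbut‑2‑en‑1‑ol (prenol)
Product: 2, (S)‑2‑bromo‑3‑chloro‑3‑methylbutan‑1‑ol
Conditions: NBS, ClTi(Oi‑Pr)3, chiral tridentate salicylaldimine–amino alcohol (Schiff base) ligand (20 mol %), hexanes, −20 °C
Reagents that add atoms: NBS, O=C1CCC(=O)N1Br; ClTi(Oi‑Pr)3, CC(C)O[Ti](Cl)(OC(C)C)OC(C)C
Why: Ti‑catalysed enantioselective bromochlorination of an allylic alcohol, in which the Ti‑bound alkene takes Br+ on one face and chloride adds anti at the distal tertiary carbon (catalyst and Markovnikov preferences agree), setting the future C10.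

**Step 2**
Reactants: 2
Product: 3, (S)‑2‑bromo‑3‑chloro‑3‑methylbutanal
Conditions: DMP, NaHCO3, CH2Cl2, 0 °C; used crude at once
Reagents that add atoms: none
Why: Dess–Martin oxidation is neutral and amine‑free, so the α‑bromo stereocentre is not epimerised and HCl is not lost by E1cB.

**Step 3**
Reactants: 4, isoprene; 5, but‑3‑yn‑2‑one
Product: 6, 1‑(4‑methylcyclohexa‑1,4‑dien‑1‑yl)ethan‑1‑one
Conditions: EtAlCl2 (20 mol %), BHT, CH2Cl2, −30 °C → rt
Reagents that add atoms: none
Why: Lewis‑acid Diels–Alder reaction of an ynone follows the "para" rule and creates no stereocentre, but the position of the enone C5=C6 bond relative to C2=C3 is what later encodes the alkene geometry.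

**Step 4**
Reactants: 6; 3
Product: 7, (3S,4S)‑4‑bromo‑5‑chloro‑3‑hydroxy‑5‑methyl‑1‑(4‑methylcyclohexa‑1,4‑dien‑1‑yl)hexan‑1‑one (anti‑bromohydrin; 9S,10S)
Conditions: LDA, THF, −78 °C; then 3, −78 °C, 15 min; AcOH quench at −78 °C
Reagents that add atoms: none
Why: Aldol addition of the kinetic α′ (methyl) lithium enolate to an α‑halo aldehyde follows the Cornforth/polar Felkin–Anh model (C–Br anti to C=O, attack past H rather than CMe2Cl) and gives the 1,2‑anti halohydrin, which sets C9 (S).

**Step 5**
Reactants: 7
Product: 8, the 9‑O‑triethylsilyl ether of 7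
Conditions: TESOTf, 2,6‑lutidine, CH2Cl2, −78 °C
Reagents that add atoms: TESOTf, CC[Si](CC)(CC)OS(=O)(=O)C(F)(F)F
Why: Low‑temperature silylation masks the aldol OH against retro‑aldol, O‑triflation and epoxide closure in the next steps, and no stereocentre is touched.

**Step 6**
Reactants: 8
Product: 9, the (Z)‑enol triflate [C6=C7(OTf)–C8], with ring B now 4‑methylcyclohex‑3‑enylidene, OTf cis to ring C1H2 and the C8 chain cis to C5H2; 9S,10S
Conditions: L‑Selectride (1.05 equiv), THF, −78 °C; then Comins' reagent, −78 → 0 °C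
Reagents that add atoms: Comins' reagent, FC(F)(F)S(=O)(=O)N(c1ccc(Cl)cn1)S(=O)(=O)C(F)(F)F
Why: Conjugate reduction with enolate trapping, where the 1‑acylcyclohexene reacts through its preferred s‑trans conformer to give the E(O)‑enolate (O trans to the former β‑carbon C5) regiospecifically, and O‑triflation freezes that geometry while the hindered alkyl halides are inert at −78 °C.

**Step 7**
Reactants: 9
Product: 10, the (2R,3S)‑2,3‑epoxide of 9
Conditions: D‑fructose‑derived Shi ketone (30 mol %), Oxone, K2CO3, Bu4NHSO4, MeCN–DMM/aq. Na2B4O7–EDTA, 0 °C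
Reagents that add atoms: Oxone (KHSO5), [K+].[O-]S(=O)(=O)OO
Why: Shi asymmetric epoxidation attacks only the electron‑rich trisubstituted C2=C3 (the vinyl triflate is deactivated), and the spiro transition‑state model that gives (R,R)‑1‑phenylcyclohexene oxide predicts (2R,3S) here, with the minor diastereomer removable.

**Step 8**
Reactants: 10
Product: 11, the (2S,3S)‑trans‑chlorohydrin (C2–Cl secondary, C3–OH tertiary), enol triflate retained
Conditions: Li2CuCl4 (LiCl/CuCl2), THF, 0 °C → rt; aq. NH4Cl
Reagents that add atoms: Li2CuCl4, [Li+].[Li+].Cl[Cu-2](Cl)(Cl)Cl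
Why: SN2 trans‑diaxial (Fürst–Plattner) epoxide opening by soft chloride occurs at the less substituted C2 with inversion, and it is unhindered because C6 is still sp2 and has no axial substituent.

**Step 9**
Reactants: 11
Product: 12, the (Z)‑allylsilane [C6=C7(CH2SiMe3)–C8], with C14H2SiMe3 cis to C1; 2S,3S,9S,10S
Conditions: Me3SiCH2ZnCl·LiCl (3 equiv), Pd(PPh3)4 (10 mol %), THF, 40 °C
Reagents that add atoms: Me3SiCH2ZnCl, C[Si](C)(C)C[Zn]Cl
Why: Negishi coupling of a vinyl triflate proceeds with retention of alkene geometry, and Pd/PPh3 with the mild zinc reagent leaves the unactivated C–Br, C–Cl and tertiary OH alone, so the nucleophilic alkene appears only after all electrophilic oxidations are finished.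

**Step 10 (key step)**
Reactants: 12
Product: 13, (2S,3S,6R,9S,10R)‑10‑bromo‑2‑chloro‑9‑(triethylsilyloxy)chamigr‑7(14)‑en‑3‑ol
Conditions: HFIP (0.01 M), 2,6‑di‑tert‑butyl‑4‑methylpyridine (2 equiv), 0 → 25 °C
Reagents that add atoms: none
Why: Proposed new method: HFIP ionises the tertiary C11–Cl with anchimeric help from the anti C10–Br to give a configurationally defined bromonium ion (closest known reactions: bromochloride‑solvolysis bromopolyene cyclisation and allylsilane‑terminated cation–olefin cyclisation); the allylsilane γ‑carbon C6 opens it at C11 anti to Br through a chair (Br equatorial by stereoelectronics, OTES axial) in which the ring carbon trans to C8 (C1) becomes equatorial and C5 axial, so Z geometry plus 10S give 6R (attack is also anti to C2–Cl), and loss of Me3Si+ from the β‑silyl cation gives only the exocyclic C7=C14 alkene.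

**Step 11**
Reactants: 13
Product: 14, (2S,3S,6R,9S,10R)‑10‑bromo‑2‑chlorochamigr‑7(14)‑ene‑3,9‑diol
Conditions: HF·pyridine, pyridine, THF, 0 °C
Reagents that add atoms: none
Why: Buffered fluoride desilylation is safe here because the cis (axial OH/equatorial Br) bromohydrin cannot close to an epoxide, and the alkene and halides are unaffected.

**Step 12**
Reactants: 14
Product: 15, the 9‑acetate of 14 (C3–OH free)
Conditions: Ac2O (1.5 equiv), pyridine, DMAP (5 mol %), CH2Cl2, 0 °C
Reagents that add atoms: Ac2O, CC(=O)OC(C)=O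
Why: Chemoselective acylation works because the secondary C9–OH reacts far faster than the tertiary β‑chloro C3–OH, and no stereocentre changes.

**Step 13**
Reactants: 15
Product: 16, 9‑acetylisoobtusol (target)
Conditions: 1‑bromo‑N,N,2‑trimethylprop‑1‑en‑1‑amine (from Ghosez's chloro‑enamine by halide exchange), CH2Cl2, −20 °C → rt
Reagents that add atoms: α‑bromoenamine, CC(C)=C(Br)N(C)C
Why: Proposed new method: the α‑bromoenamine converts the tertiary OH into an alkoxyiminium bromide under neutral conditions (known Ghosez‑type deoxyhalogenation of tertiary alcohols), ionisation is assisted by the antiperiplanar C2–Cl (unsymmetrical chloronium, as in known chloride‑participation retentions), and bromide attacks the more cationic C3 anti to Cl, giving net retention and the trans C2–Cl/C3–Br array with no free HBr to attack C7=C14.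

**Compound list**
1 | 3‑methylbut‑2‑en‑1‑ol | CC(C)=CCO | starting material
2 | (S)‑2‑bromo‑3‑chloro‑3‑methylbutan‑1‑ol | OC[C@H](Br)C(C)(C)Cl | intermediate
3 | (S)‑2‑bromo‑3‑chloro‑3‑methylbutanal | O=C[C@H](Br)C(C)(C)Cl | intermediate
4 | isoprene | C=CC(C)=C | starting material
5 | but‑3‑yn‑2‑one | CC(=O)C#C | starting material
6 | 1‑(4‑methylcyclohexa‑1,4‑dien‑1‑yl)ethan‑1‑one | CC(=O)C1=CCC(C)=CC1 | intermediate
7 | (9S,10S) anti‑aldol (β‑hydroxy‑γ‑bromo‑δ‑chloro ketone) | CC1=CCC(=CC1)C(=O)C[C@H](O)[C@H](Br)C(C)(C)Cl | intermediate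
8 | 9‑O‑TES ether of 7 | CC1=CCC(=CC1)C(=O)C[C@H](O[Si](CC)(CC)CC)[C@H](Br)C(C)(C)Cl | intermediate
9 | (Z)‑enol triflate (OTf cis to C1) | FC(F)(F)S(=O)(=O)O/C(C[C@H](O[Si](CC)(CC)CC)[C@H](Br)C(C)(C)Cl)=C1/CCC(C)=CC1 | intermediate
10 | (2R,3S)‑epoxide of 9 | FC(F)(F)S(=O)(=O)O/C(C[C@H](O[Si](CC)(CC)CC)[C@H](Br)C(C)(C)Cl)=C1/CC[C@]2(C)O[C@@H]2C1 | intermediate
11 | (2S,3S)‑chlorohydrin enol triflate | FC(F)(F)S(=O)(=O)O/C(C[C@H](O[Si](CC)(CC)CC)[C@H](Br)C(C)(C)Cl)=C1/CC[C@](C)(O)[C@@H](Cl)C1 | intermediate
12 | (Z)‑allylsilane cyclisation precursor | C[Si](C)(C)C/C(C[C@H](O[Si](CC)(CC)CC)[C@H](Br)C(C)(C)Cl)=C1/CC[C@](C)(O)[C@@H](Cl)C1 | intermediate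
13 | (2S,3S,6R,9S,10R) spirocycle, 9‑OTES, 3‑OH | C=C1C[C@H](O[Si](CC)(CC)CC)[C@H](Br)C(C)(C)[C@@]12CC[C@](C)(O)[C@@H](Cl)C2 | intermediate
14 | 3,9‑diol | C=C1C[C@H](O)[C@H](Br)C(C)(C)[C@@]12CC[C@](C)(O)[C@@H](Cl)C2 | intermediate
15 | 9‑acetate, 3‑OH chlorohydrin | C=C1C[C@H](OC(C)=O)[C@H](Br)C(C)(C)[C@@]12CC[C@](C)(O)[C@@H](Cl)C2 | intermediate
16 | 9‑acetylisoobtusol | C=C1C[C@H](OC(C)=O)[C@H](Br)C(C)(C)[C@@]12CC[C@](C)(Br)[C@@H](Cl)C2 | target

**Totals**
Total steps: 13. Longest linear sequence: 12 (1→2→3→7→8→9→10→11→12→13→14→15→16).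

**Three steps most likely to fail**
1. **Step 10 (spirocyclisation).**
   - Risks: two fully substituted carbons must bond; the axial OTES adds strain; E1 elimination, HFIP capture or protodesilylation may compete.
   - Fallback: change the electrophile. Carry a C9 ketone/C10=C11 enone side chain, made by aldol of 6 with 3‑methylbut‑2‑enal and later oxidation. Close ring A by intramolecular Hosomi–Sakurai 1,4‑addition (EtAlCl2). Trap the regiodefined enolate with NBS at C10, then reduce with DIBAL‑H to the cis‑bromohydrin.
2. **Step 13 (tertiary bromide with retention).**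
   - Risks: E1 elimination, or bromide attack at C2.
   - Fallback: switch to a radical route. Convert C3–OH into its cesium oxalate and run a photoredox decarboxylative deoxybromination with a Br‑atom donor (BrCCl3 or diethyl bromomalonate). The β‑chloro tertiary radical should be brominated anti to C2–Cl.
3. **Step 6 (1,4‑ versus 1,2‑reduction and E(O)‑enolate fidelity).**
   - Risk: alkene geometry controls C6, so any leakage gives the 6‑epimer.
   - Fallback: take the geometry from an alkyne instead. Use Cu‑catalysed chelation‑controlled anti‑carbomagnesiation/iodination of a 2‑alkyn‑1‑ol, then B‑alkyl Suzuki coupling, then ring‑closing metathesis to build ring B around the pre‑set tetrasubstituted alkene.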